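**Retrosynthetic overview** (cyclohexane locants: C1 = CH with the acetoxypropyl chain, C2 = quaternary C, C3 = CHCH3, C4 and C5 = CH2, C6 = C(=CMe2))
1. Endgame: 19 comes from acetylation and desilylation after Pd C–O coupling of neopentyl alcohol 15 with 7-bromocoumarin 16. Alcohol 15 comes from the α-quaternary aldehyde 14.
2. Enabling feature: C2 is quaternary and carries CH3 plus an exocyclic oxygenated carbon (the CH2OAr carbon), next to C1–H. Moving that exocyclic carbon back into the ring between C2 and C1 turns the cyclohexane into a 1-methylcycloheptene oxide (13). Aldehyde 14 is therefore its Meinwald ring-contraction product, and the seven-membered ring revealed is a cyclohepta-1,4-diene.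
3. The C6 isopropylidene is a masked enoate whose ester carbon becomes the CMe2 carbon (MeLi, dehydration, 1,4-hydrogenation). This keeps that alkene electron-poor while the other alkene is epoxidised.
4. Key disconnection: cycloheptadiene 9 comes from a formal [4+3] of vinyldiazoacetate 7 (the C6–C5–C4 unit) with the acyclic (4Z,6E)-diene 5. It forms the C6–C1 and C4–C3 bonds and both CH stereocentres in one flask.
5. Order of rings: cyclopropane (transient), then cycloheptadiene, then oxirane, then cyclohexane. The coumarin is bought intact.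

Key step: step 4

Assumption: the sense of induction of Rh2(R-DOSP)4 is extrapolated from its cyclopropanation model, with the allyl-stabilised diene carbon taking the place of a benzylic carbon. Should the antipode form, Rh2(S-DOSP)4 is used and nothing else changes.

**Step 1**
Reactants: 1 (4-bromobutoxy)(tert-butyl)dimethylsilane
Product: 2 [4-(tert-butyldimethylsilyloxy)butyl]triphenylphosphonium bromide
Conditions: PPh3, toluene, 110 °C
Reagents that add atoms: triphenylphosphine, c1ccc(cc1)P(c1ccccc1)c1ccccc1
Why: SN2 quaternisation of the phosphine by the unhindered primary bromide (phosphonium salt formation) leaves the silyl ether untouched.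

**Step 2**
Reactants: 2 [4-(tert-butyldimethylsilyloxy)butyl]triphenylphosphonium bromide; 3 tiglic aldehyde, (E)-2-methylbut-2-enal
Product: 5 tert-butyl{[(4Z,6E)-6-methylocta-4,6-dien-1-yl]oxy}dimethylsilane, via phosphorus ylide 4 (not isolated)
Conditions: NaHMDS, THF, 0 °C; then 3, −78 °C → rt
Reagents that add atoms: none
Why: Wittig olefination with a non-stabilised ylide under lithium-free conditions is kinetically Z-selective, and the E geometry of the trisubstituted alkene is carried over unchanged from tiglic aldehyde.

**Step 3**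
Reactants: 6 methyl but-3-enoate
Product: 7 methyl 2-diazobut-3-enoate
Conditions: p-ABSA, DBU, MeCN, 0 °C; extracted into cold pentane and used at once
Reagents that add atoms: 4-acetamidobenzenesulfonyl azide (p-ABSA), CC(=O)Nc1ccc(cc1)S(=O)(=O)N=[N+]=[N-]
Why: Regitz diazo transfer works because the CH2 is both allylic and α to the ester and is deprotonated by DBU; the product is kept cold because it slowly electrocyclises to a pyrazole.

**Step 4**
Reactants: 5 tert-butyl{[(4Z,6E)-6-methylocta-4,6-dien-1-yl]oxy}dimethylsilane (1.5 equiv); 7 methyl 2-diazobut-3-enoate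
Product: 9 methyl (4S,7R)-7-[3-(tert-butyldimethylsilyloxy)propyl]-4,5-dimethylcyclohepta-1,5-diene-1-carboxylate, via cis-divinylcyclopropane 8 (not isolated)
Conditions: Rh2(R-DOSP)4 (1 mol %), hexanes, −40 °C, slow addition of 7; then toluene added, 110 °C, same flask
Reagents that add atoms: none
Why: The catalyst extrudes N2 from 7 to give a donor/acceptor rhodium vinylcarbenoid that adds in a concerted asynchronous [2+1] manner to the Z-disubstituted C4=C5 alkene of 5 (carbenoid carbon to C4, first lasting bond) to give the all-cis divinylcyclopropane 8, which on heating undergoes the [3,3] divinylcyclopropane–cycloheptadiene (Cope) rearrangement through the only accessible boat transition state, breaking the temporary carbenoid-carbon–C5 bond and joining the vinyl CH2 to C7 of the diene (second lasting bond). The closest known reaction type is the tandem asymmetric cyclopropanation/Cope rearrangement (formal [4+3] cycloaddition) of vinyldiazoacetates with acyclic dienes, including Z,E-dienes that react at the cis alkene and need heat for the sigmatropic step. The three-membered ring closes by carbene [2+1] cycloaddition and the seven-membered ring by [3,3] ring expansion, overall suprafacial on the s-cis diene. The side-chain stereocentre (C7 of 9) is set absolutely by the chiral dirhodium carboxylate in the stereospecific syn cyclopropanation, and the CHCH3 centre (C4 of 9) follows from it through the boat geometry, the Z alkene placing the chain "inside" and the E alkene placing the methyl "outside", hence trans. The step needs site selectivity for the disubstituted over the trisubstituted alkene and over C–H insertion, which is secured because these carbenoids cyclopropanate cis-1,2-disubstituted alkenes but are sterically shut out from trisubstituted and trans alkenes (any E,E-diene contaminant stays inert), while orientation is fixed by allylic stabilisation of the developing charge at C5. The ester is both the acceptor group that tames the carbenoid and the later CMe2 carbon.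

**Step 5**
Reactants: 9 methyl (4S,7R)-7-[3-(tert-butyldimethylsilyloxy)propyl]-4,5-dimethylcyclohepta-1,5-diene-1-carboxylate
Product: 10 methyl (4S,5S,6R,7S)-7-[3-(tert-butyldimethylsilyloxy)propyl]-5,6-epoxy-4,5-dimethylcyclohept-1-ene-1-carboxylate (oxygen anti to the side chain, syn to the C4 methyl)
Conditions: D-fructose-derived Shi ketone (30 mol %), Oxone, K2CO3, Bu4NHSO4, MeCN–DMM/aq. borate–EDTA buffer, 0 °C
Reagents that add atoms: potassium peroxymonosulfate (Oxone), [K+].[O-]S(=O)(=O)OO
Why: In the Shi epoxidation the electrophilic chiral dioxirane ignores the ester-conjugated alkene and, by the spiro transition-state model for trisubstituted and 1-substituted cyclic alkenes, should deliver oxygen anti to the side chain under reagent control, since the two allylic substituents lie on opposite faces and leave little substrate bias, setting both oxirane carbons.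

**Step 6**
Reactants: 10 methyl (4S,5S,6R,7S)-7-[3-(tert-butyldimethylsilyloxy)propyl]-5,6-epoxy-4,5-dimethylcyclohept-1-ene-1-carboxylate
Product: 11 2-{(4S,5S,6R,7S)-7-[3-(tert-butyldimethylsilyloxy)propyl]-5,6-epoxy-4,5-dimethylcyclohept-1-en-1-yl}propan-2-ol
Conditions: MeLi (2.5 equiv), THF, −78 °C; H2O quench at −78 °C
Reagents that add atoms: methyllithium, [Li]C
Why: Double 1,2-addition of the organolithium to the ester gives the tertiary allylic alcohol, the trisubstituted epoxide being inert at −78 °C and the cold quench keeping the alkoxide from opening it.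

**Step 7**
Reactants: 11 2-{(4S,5S,6R,7S)-7-[3-(tert-butyldimethylsilyloxy)propyl]-5,6-epoxy-4,5-dimethylcyclohept-1-en-1-yl}propan-2-ol
Product: 12 (4S,5S,6R,7S)-7-[3-(tert-butyldimethylsilyloxy)propyl]-5,6-epoxy-4,5-dimethyl-1-(prop-1-en-2-yl)cyclohept-1-ene
Conditions: Burgess reagent, toluene, 60 °C
Reagents that add atoms: none
Why: Burgess dehydration (syn Ei elimination of the sulfamate) can only take a methyl hydrogen because the ring carbon next to the carbinol is sp2, so a single 1,3-diene forms under neutral conditions that spare the epoxide.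

**Step 8**
Reactants: 12 (4S,5S,6R,7S)-7-[3-(tert-butyldimethylsilyloxy)propyl]-5,6-epoxy-4,5-dimethyl-1-(prop-1-en-2-yl)cyclohept-1-ene
Product: 13 (1S,2R,3S,7S)-3-[3-(tert-butyldimethylsilyloxy)propyl]-1,2-epoxy-1,7-dimethyl-4-(propan-2-ylidene)cycloheptane
Conditions: (η6-naphthalene)Cr(CO)3 (15 mol %), H2 (50 atm), THF, 45 °C
Reagents that add atoms: none
Why: Arene–Cr(CO)3-catalysed 1,4-hydrogenation adds H2 only across the termini of the s-cis diene, a known route from 1-alkenylcycloalkenes to exocyclic alkenes, which places the remaining double bond exactly between the ring carbon and the CMe2 carbon and leaves epoxide and silyl ether alone.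

**Step 9**
Reactants: 13 (1S,2R,3S,7S)-3-[3-(tert-butyldimethylsilyloxy)propyl]-1,2-epoxy-1,7-dimethyl-4-(propan-2-ylidene)cycloheptane
Product: 14 (1S,2S,6S)-2-[3-(tert-butyldimethylsilyloxy)propyl]-1,6-dimethyl-3-(propan-2-ylidene)cyclohexane-1-carbaldehyde
Conditions: MABR [methylaluminium bis(4-bromo-2,6-di-tert-butylphenoxide), 20 mol %], CH2Cl2, −78 → −40 °C; cold NaF/H2O quench
Reagents that add atoms: none
Why: In this Meinwald (semipinacol-type) rearrangement the bulky aluminium Lewis acid ionises the tertiary C–O bond and favours alkyl over hydride shift, so the allylic ring carbon bearing the side chain migrates with retention to the tertiary carbon anti to the leaving oxygen (inversion there), contracting the ring and translating the epoxide configuration into the quaternary stereocentre.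

**Step 10**
Reactants: 14 (1S,2S,6S)-2-[3-(tert-butyldimethylsilyloxy)propyl]-1,6-dimethyl-3-(propan-2-ylidene)cyclohexane-1-carbaldehyde
Product: 15 {(1S,2S,6S)-2-[3-(tert-butyldimethylsilyloxy)propyl]-1,6-dimethyl-3-(propan-2-ylidene)cyclohexyl}methanol
Conditions: NaBH4, MeOH, 0 °C
Reagents that add atoms: none
Why: Borohydride reduction of the non-enolisable aldehyde touches no stereocentre and no alkene.

**Step 11**
Reactants: 15 {(1S,2S,6S)-2-[3-(tert-butyldimethylsilyloxy)propyl]-1,6-dimethyl-3-(propan-2-ylidene)cyclohexyl}methanol; 16 7-bromocoumarin (7-bromo-2H-chromen-2-one)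
Product: 17 7-({(1S,2S,6S)-2-[3-(tert-butyldimethylsilyloxy)propyl]-1,6-dimethyl-3-(propan-2-ylidene)cyclohexyl}methoxy)-2H-chromen-2-one
Conditions: [(allyl)PdCl]2 (2 mol %), RockPhos (6 mol %), Cs2CO3, toluene, 90 °C
Reagents that add atoms: none
Why: Pd-catalysed C–O cross-coupling (Buchwald–Hartwig etherification) forms the aryl–oxygen bond, so no substitution at the neopentyl carbon is needed; the bulky biaryl phosphine favours reductive elimination over β-hydride elimination, the electron-poor bromide is a good partner, and carbonate in toluene spares the lactone.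

**Step 12**
Reactants: 17 7-({(1S,2S,6S)-2-[3-(tert-butyldimethylsilyloxy)propyl]-1,6-dimethyl-3-(propan-2-ylidene)cyclohexyl}methoxy)-2H-chromen-2-one
Product: 18 7-{[(1S,2S,6S)-2-(3-hydroxypropyl)-1,6-dimethyl-3-(propan-2-ylidene)cyclohexyl]methoxy}-2H-chromen-2-one
Conditions: HF·pyridine, THF–pyridine, 0 °C → rt
Reagents that add atoms: none
Why: Fluoride-driven desilylation under buffered conditions leaves lactone, aryl ether and tetrasubstituted alkene intact.

**Step 13**
Reactants: 18 7-{[(1S,2S,6S)-2-(3-hydroxypropyl)-1,6-dimethyl-3-(propan-2-ylidene)cyclohexyl]methoxy}-2H-chromen-2-one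
Product: 19 3-[(1S,2S,3S)-2,3-dimethyl-2-{[(2-oxo-2H-chromen-7-yl)oxy]methyl}-6-(propan-2-ylidene)cyclohexyl]propyl acetate (target)
Conditions: Ac2O, pyridine, DMAP (cat.), CH2Cl2, rt
Reagents that add atoms: acetic anhydride, CC(=O)OC(C)=O
Why: DMAP-catalysed acylation of the unhindered primary alcohol completes the target without touching any stereocentre.

**Compound list**
1 | (4-bromobutoxy)(tert-butyl)dimethylsilane | CC(C)(C)[Si](C)(C)OCCCCBr | starting material
2 | [4-(tert-butyldimethylsilyloxy)butyl]triphenylphosphonium bromide | CC(C)(C)[Si](C)(C)OCCCC[P+](c1ccccc1)(c1ccccc1)c1ccccc1.[Br-] | intermediate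
3 | tiglic aldehyde, (E)-2-methylbut-2-enal | C/C=C(\C)C=O | starting material
4 | [4-(tert-butyldimethylsilyloxy)butylidene]triphenylphosphorane | CC(C)(C)[Si](C)(C)OCCCC=P(c1ccccc1)(c1ccccc1)c1ccccc1 | intermediate
5 | tert-butyl{[(4Z,6E)-6-methylocta-4,6-dien-1-yl]oxy}dimethylsilane | C/C=C(\C)/C=C\CCCO[Si](C)(C)C(C)(C)C | intermediate
6 | methyl but-3-enoate | COC(=O)CC=C | starting material
7 | methyl 2-diazobut-3-enoate | COC(=O)C(=[N+]=[N-])C=C | intermediate
8 | methyl 2-[(E)-but-2-en-2-yl]-3-[3-(tert-butyldimethylsilyloxy)propyl]-1-vinylcyclopropane-1-carboxylate (vinyl, butenyl and side chain all cis) | CC(C)(C)[Si](C)(C)OCCC[C@@H]1[C@H](/C(C)=C/C)[C@@]1(C=C)C(=O)OC | intermediate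
9 | methyl (4S,7R)-7-[3-(tert-butyldimethylsilyloxy)propyl]-4,5-dimethylcyclohepta-1,5-diene-1-carboxylate | CC(C)(C)[Si](C)(C)OCCC[C@H]1C(C(=O)OC)=CC[C@H](C)C(C)=C1 | intermediate
10 | methyl (4S,5S,6R,7S)-7-[3-(tert-butyldimethylsilyloxy)propyl]-5,6-epoxy-4,5-dimethylcyclohept-1-ene-1-carboxylate | CC(C)(C)[Si](C)(C)OCCC[C@H]1C(C(=O)OC)=CC[C@H](C)[C@]2(C)O[C@H]12 | intermediate
11 | 2-{(4S,5S,6R,7S)-7-[3-(tert-butyldimethylsilyloxy)propyl]-5,6-epoxy-4,5-dimethylcyclohept-1-en-1-yl}propan-2-ol | CC(C)(C)[Si](C)(C)OCCC[C@H]1C(C(C)(C)O)=CC[C@H](C)[C@]2(C)O[C@H]12 | intermediate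
12 | (4S,5S,6R,7S)-7-[3-(tert-butyldimethylsilyloxy)propyl]-5,6-epoxy-4,5-dimethyl-1-(prop-1-en-2-yl)cyclohept-1-ene | CC(C)(C)[Si](C)(C)OCCC[C@H]1C(C(C)=C)=CC[C@H](C)[C@]2(C)O[C@H]12 | intermediate
13 | (1S,2R,3S,7S)-3-[3-(tert-butyldimethylsilyloxy)propyl]-1,2-epoxy-1,7-dimethyl-4-(propan-2-ylidene)cycloheptane | CC(C)(C)[Si](C)(C)OCCC[C@H]1C(=C(C)C)CC[C@H](C)[C@]2(C)O[C@H]12 | intermediate
14 | (1S,2S,6S)-2-[3-(tert-butyldimethylsilyloxy)propyl]-1,6-dimethyl-3-(propan-2-ylidene)cyclohexane-1-carbaldehyde | CC(C)(C)[Si](C)(C)OCCC[C@H]1C(=C(C)C)CC[C@H](C)[C@]1(C)C=O | intermediate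
15 | {(1S,2S,6S)-2-[3-(tert-butyldimethylsilyloxy)propyl]-1,6-dimethyl-3-(propan-2-ylidene)cyclohexyl}methanol | CC(C)(C)[Si](C)(C)OCCC[C@H]1C(=C(C)C)CC[C@H](C)[C@]1(C)CO | intermediate
16 | 7-bromocoumarin | Brc1ccc2ccc(=O)oc2c1 | starting material
17 | 7-({(1S,2S,6S)-2-[3-(tert-butyldimethylsilyloxy)propyl]-1,6-dimethyl-3-(propan-2-ylidene)cyclohexyl}methoxy)-2H-chromen-2-one | CC(C)(C)[Si](C)(C)OCCC[C@H]1C(=C(C)C)CC[C@H](C)[C@]1(C)COc1ccc2ccc(=O)oc2c1 | intermediate
18 | 7-{[(1S,2S,6S)-2-(3-hydroxypropyl)-1,6-dimethyl-3-(propan-2-ylidene)cyclohexyl]methoxy}-2H-chromen-2-one | OCCC[C@H]1C(=C(C)C)CC[C@H](C)[C@]1(C)COc1ccc2ccc(=O)oc2c1 | intermediate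
19 | 3-[(1S,2S,3S)-2,3-dimethyl-2-{[(2-oxo-2H-chromen-7-yl)oxy]methyl}-6-(propan-2-ylidene)cyclohexyl]propyl acetate | CC(=O)OCCC[C@H]1C(=C(C)C)CC[C@H](C)[C@]1(C)COc1ccc2ccc(=O)oc2c1 | target

**Total step count:** 13. **Longest linear sequence:** 12 steps (1 → 19 through steps 1, 2 and 4–13).

**Steps most likely to fail**

Step 4.
- What may go wrong: electrocyclisation of the labile diazo ester before carbene transfer; carbenoid attack at the trisubstituted alkene or at allylic C–H bonds; a homodienyl 1,5-hydrogen shift overtaking the Cope step in the crowded all-cis cyclopropane; insufficient enantioselection.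
- Fallback, setting out from 5 and coming back at 9: the three-carbon partner is exchanged for a bench-stable one at the β-keto ester oxidation level, and the extra oxygen is removed afterwards. Methyl acetoacetate is converted by diazo transfer (p-ABSA, Et3N) into methyl 2-diazo-3-oxobutanoate F1. TBSOTf/Et3N then gives methyl 3-(tert-butyldimethylsilyloxy)-2-diazobut-3-enoate F2. This siloxyvinyldiazoacetate undergoes the same formal [4+3] with 5 under an adamantylglycine-derived dirhodium catalyst, Rh2(PTAD)4 of the appropriate handedness, to give the silyl enol ether cycloadduct F3. CsF/PhNTf2 converts the enol silane selectively into the enol triflate F4. Pd(OAc)2/PPh3/HCO2H/Bu3N hydrogenolysis then gives 9.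

Step 9.
- What may go wrong: hydride shift or proton loss competing with ring-bond migration; capture of the developing cation by the nucleophilic tetrasubstituted alkene; a Lewis-acid-promoted carbonyl-ene reaction between the new aldehyde and the isopropylidene group.
- Fallback, setting out from 10 and coming back at 14: the order is inverted, so that the cationic step runs while the second alkene is still an electron-poor enoate and the isopropylidene is unveiled last under neutral conditions. MABR rearranges 10 to the formyl enoate F5. Lithium morpholide masks the aldehyde in situ as the α-amino alkoxide F6. MeLi then converts the ester, and aqueous work-up releases the hydroxy aldehyde F7. Burgess dehydration gives the dienal F8. The chromium-catalysed 1,4-hydrogenation of step 8 then gives 14.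

Step 5.
- What may go wrong: poor facial selectivity through mismatched double diastereoselection, if the substrate prefers attack syn to the side chain; slow oxidation of the hindered alkene with decay of the ketone catalyst.
- Fallback, setting out from 9 and coming back at 10: the substrate's own bias is used, with inverted outcome. NBS in aqueous DME forms the bromonium ion on the more accessible face, and water opens it at the tertiary carbon from the opposite face to give the trans-bromohydrin F9. K2CO3/MeOH then closes the oxirane with inversion at the secondary carbon. This places oxygen on the face opposite to the one an electrophilic oxidant attacks.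

**Further compounds**
F1 | step 4 | methyl 2-diazo-3-oxobutanoate | COC(=O)C(=[N+]=[N-])C(C)=O
F2 | step 4 | methyl 3-(tert-butyldimethylsilyloxy)-2-diazobut-3-enoate | COC(=O)C(=[N+]=[N-])C(=C)O[Si](C)(C)C(C)(C)C
F3 | step 4 | methyl (4S,7R)-2-(tert-butyldimethylsilyloxy)-7-[3-(tert-butyldimethylsilyloxy)propyl]-4,5-dimethylcyclohepta-1,5-diene-1-carboxylate | CC(C)(C)[Si](C)(C)OCCC[C@H]1C(C(=O)OC)=C(O[Si](C)(C)C(C)(C)C)C[C@H](C)C(C)=C1
F4 | step 4 | methyl (4S,7R)-7-[3-(tert-butyldimethylsilyloxy)propyl]-4,5-dimethyl-2-(trifluoromethylsulfonyloxy)cyclohepta-1,5-diene-1-carboxylate | CC(C)(C)[Si](C)(C)OCCC[C@H]1C(C(=O)OC)=C(OS(=O)(=O)C(F)(F)F)C[C@H](C)C(C)=C1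
F5 | step 9 | methyl 6-[3-(tert-butyldimethylsilyloxy)propyl]-5-formyl-4,5-dimethylcyclohex-1-ene-1-carboxylate (ring configuration as in 14) | CC(C)(C)[Si](C)(C)OCCC[C@H]1C(C(=O)OC)=CC[C@H](C)[C@]1(C)C=O
F6 | step 9 | lithium α-morpholino alkoxide of F5 (carbinol carbon unassigned) | CC(C)(C)[Si](C)(C)OCCC[C@H]1C(C(=O)OC)=CC[C@H](C)[C@]1(C)C([O-])N1CCOCC1.[Li+]
F7 | step 9 | 2-[3-(tert-butyldimethylsilyloxy)propyl]-3-(2-hydroxypropan-2-yl)-1,6-dimethylcyclohex-3-ene-1-carbaldehyde (ring configuration as in 14) | CC(C)(C)[Si](C)(C)OCCC[C@H]1C(C(C)(C)O)=CC[C@H](C)[C@]1(C)C=O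
F8 | step 9 | 2-[3-(tert-butyldimethylsilyloxy)propyl]-1,6-dimethyl-3-(prop-1-en-2-yl)cyclohex-3-ene-1-carbaldehyde (ring configuration as in 14) | CC(C)(C)[Si](C)(C)OCCC[C@H]1C(C(C)=C)=CC[C@H](C)[C@]1(C)C=O
F9 | step 5 | methyl 6-bromo-7-[3-(tert-butyldimethylsilyloxy)propyl]-5-hydroxy-4,5-dimethylcyclohept-1-ene-1-carboxylate (tertiary OH anti to the side chain, Br syn to it) | CC(C)(C)[Si](C)(C)OCCC[C@H]1C(C(=O)OC)=CC[C@H](C)[C@](C)(O)[C@H]1Br
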